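## Structural features

The target is a germacranolide: a ten-membered carbocycle (C1–C10) fused at C6–C7 to a butenolide (O–C6, C7=C11, C12=O) whose C11 carries the acetoxymethyl carbon C13. The C4–C5 bond is a cis-epoxide (C3 and C6 on the same side, methyl on C4), so C4, C5 and C6 are contiguous stereocentres. C8 (methacrylate carbinol) is separated from C6 only by the sp2 carbon C7, and the quaternary C10 (methyl, acetate) lies 1,3 to C8 and next to the C1 ketone. The five centres read 4R,5S,6R,8S,10R in the target and in the seco thioester and the cyclised ketone of the ring closure, so no structural correction was needed; C6 changes from S to R on epoxidation only because C5 then outranks C7. Fragile groups are the butenolide C6–H beside the epoxide (base opens the epoxide through the furanolate), the epoxide itself (acid, iodide with a Lewis acid), the allylic C13 acetate (low-valent metals, SN2′), the methacrylate (radicals, nucleophiles) and the β-acyloxy carbonyl relationships around C10. The real difficulty is closing a ten-membered ring that already holds all of this without base, acid or a free carbanion. The route uses the fact that the C1 ketone is flanked by quaternary C10 and the C2 methylene: C1 comes from an acyl electrophile on C10, C2 from a primary iodide, and the two are joined under reducing nickel catalysis.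

## Logic of the disconnections

31 ⇒ 30 ⇒ 29 ⇒ 28. The C8–O methacryloyl and C13–O acetyl bonds are cut last. The methacrylate is a radical and Michael acceptor, and an allylic acetate at C13 is an electrophile for zerovalent nickel or palladium, so both oxygens are carried as triethylsilyl ethers through the ring closure. This costs one step and demands selective acetylation of the primary C13 hydroxyl of 29 before the secondary C8 hydroxyl is esterified.

28 ⇒ 27. The C1–C2 bond is cut, which opens the ten-membered ring to a 2-pyridyl thioester at C1 and a primary iodide at C2. This is the only ring bond whose formation needs no enolate and creates no stereocentre. The forward step must beat oligomerisation and leave epoxide, butenolide, acetate and silyl ethers alone.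

27 ⇒ 26 ⇒ 25 ⇒ 24 ⇒ 23. These are functional-group changes only: C–S from the acid, the acid from an allyl ester, C–I from the alcohol, the alcohol from a PMB ether. Each unmasking is neutral (zerovalent palladium, DDQ, phosphine/iodine), as the epoxide/butenolide pair requires. The iodide is made before the thioester so that the active ester is never exposed to imidazole.

23 ⇒ 22. The epoxide oxygen is removed to give the 4Z alkene. The epoxide is placed after all iodide, Lewis acid and ketone chemistry because MgI2 opens epoxides and the C8 ketone 20 would be base-labile with an epoxide beside C6. Face selectivity must therefore come from the C6 stereocentre without a free hydroxyl.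

22 ⇒ 21 ⇒ 20 ⇒ 19 ⇒ 11 + 18. The C7–C8 bond is cut (alkenyl iodide plus aldehyde). This is the most convergent cut and separates the lactate-derived C8–C10/C1 unit from the butenolide. The coupling cannot be relied on to control C8, so C8 is set afterwards by reagent-controlled reduction of ketone 20.

11 ⇒ 10 ⇒ 8. The C7–I, C11–C13 and O–C12 bonds are cut in one operation (iodide addition, formaldehyde aldol, lactonisation). This reduces the tetrasubstituted butenolide to a γ-hydroxy ynoate. The forward step needs the geometric isomer with C6–O cis to the ester, which is drained by lactonisation.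

8 ⇒ 6 + 7. The C6–C7 bond is cut (alkynylation of an enal). C6 is set by a chiral catalyst and later controls C4 and C5.

6 ⇒ 5 ⇒ 4 ⇒ 3 ⇒ 2 ⇒ 1. The C4–methyl bond is cut (syn-methylcupration of an ynoate) and the C5–C6 bond comes from acylation of an acetylide. The Z geometry, which becomes the cis-epoxide, rests on the syn addition.

18 ⇒ 16 ⇒ 15 ⇒ 14 ⇒ 13 ⇒ 12. The C9–C10 bond is cut (enolate alkylation with retention through a pivalaldehyde acetal), and C8 is revealed by ozonolysis of a prenyl group. A prenyl group rather than allyl is used so that it can be cleaved beside the allyl ester.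

## Other disconnections considered

Alternative 1: The cut is C7–C11 of a saturated lactone. In the forward step Rh2(OAc)4 decomposes the C6 allyl diazomalonate A2 and the carbene inserts into a C7–H bond to give lactone A1.
- In its favour: 1,5 C–H insertion to a γ-lactone is a well-established ring size, and the butenolide would appear only at the very end. On that point it is better than the chosen plan, which carries the C6–H/epoxide pair through nine steps.
- Against it: A2 already contains the complete ten-membered ring with ketone, tertiary acetate, epoxide and C8 ester, so the hard ring closure is postponed, not solved.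
- Against it: the carbene must choose the C7 methylene (deactivated by the acyloxy group on C8) over the epoxide C5–H, which is also 1,5, over cyclopropanation of its own allyl ester, and over ylide formation at the epoxide or ketone oxygen.
- Against it: A1 still needs dehydrogenation to C7=C11, reduction of the ester carbon to C13–OH beside a lactone and a ketone, and an ester exchange at C8.
- Comparison: the chosen plan builds the butenolide with C13 at the right oxidation level in one step and forms no stereocentre late; A1 would need at least four more steps after its key step and a separate ring synthesis.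

Alternative 2: The cut is C8–C9, formed while C1–C6 breaks (ring expansion). In the forward step KH with 18-crown-6 ionises the trans-divinylcyclohexenol A4 and the anionic oxy-Cope rearrangement gives dienone A3.
- In its favour: the ten-membered ring comes from a six-membered terpene-derived ring without high dilution. The 4Z geometry is inherited from the ring, the 1(10)E geometry from a chair transition state, and C8 from the enol ether geometry. As a ring-forming event this is better precedented than the nickel closure.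
- Against it: A3 is far from the target's oxidation pattern. The 1(10)-alkene must become a C1 ketone and a C10 tertiary acetate of defined configuration, the C6 ketone must become the lactone oxygen, C7 needs the C11–C13 unit and the C7=C11 alkene, and the epoxide is still missing.
- Against it: all of this must be done on a conformationally mobile ring, where face selectivity is hard to predict.
- Comparison: ring formation is superior, functionalisation clearly inferior and longer (a dozen or more steps after A3). The chosen plan fixes C6, C8 and C10 in acyclic intermediates by reagent or chiral-pool control.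

Alternative 3: The cuts are C6–C7 and O–C12. In the forward step CrCl2 with catalytic NiCl2 converts the alkenyl iodide of seco enal A6 into an alkenylchromium, which adds to the C6 aldehyde; the alkoxide then lactonises to macrocyclic butenolide A5.
- In its favour: chromium-mediated macrocyclisation is a documented reaction class, the alkenylchromium is acyclic, ring and lactone form together, and the C1–C2 ketone bond of A6 could be made by the nickel coupling in its known intermolecular form. On precedent it is the equal or the better of the chosen plan.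
- Against it: C6 is created during ring closure with only conformational bias.
- Against it: the epoxide must then be placed on the macrocyclic 4Z-alkene of A5, where the face is dictated by ring shape and not by design.
- Against it: A6 holds an enolisable ketone and a Z-enal that isomerises easily.
- Comparison: the step count is about equal and both closures are neutral. The chosen plan completes all five stereocentres before cyclisation, so the ring closure has only to form one bond.

Key step: step 23

Assumption: the (R,R) antipode of ProPhenol is taken to deliver the zinc alkynylide to the Re face of enal 6 (4S carbinol 8); if the sense proves opposite, the (S,S) ligand is used with nothing else changed.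

## Steps

Step 1
Reactants: 1 but-3-yn-1-ol
Product: 2 1-[(but-3-yn-1-yloxy)methyl]-4-methoxybenzene
Conditions: NaH, 4-methoxybenzyl chloride, Bu4NI (cat.), THF, 0 °C → rt
Reagents that add atoms: 4-methoxybenzyl chloride, COc1ccc(CCl)cc1
Why: Williamson ether synthesis; NaH removes only the hydroxyl proton, and the PMB ether is chosen because it can later be removed oxidatively beside silyl ethers and an epoxide.

Step 2
Reactants: 2 1-[(but-3-yn-1-yloxy)methyl]-4-methoxybenzene
Product: 3 methyl 5-[(4-methoxybenzyl)oxy]pent-2-ynoate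
Conditions: n-BuLi, THF, −78 °C; ClCO2Me, −78 → 0 °C
Reagents that add atoms: methyl chloroformate, COC(=O)Cl
Why: Acylation of a lithium acetylide; gives the ynoate that holds C2–C6.

Step 3
Reactants: 3 methyl 5-[(4-methoxybenzyl)oxy]pent-2-ynoate
Product: 4 methyl (2Z)-5-[(4-methoxybenzyl)oxy]-3-methylpent-2-enoate
Conditions: Me2CuLi, THF, −78 °C; MeOH then aq. NH4Cl at −78 °C
Reagents that add atoms: lithium dimethylcuprate (Me2CuLi), [Li+].C[Cu-]C
Why: Syn carbocupration of an ynoate; kept and quenched at −78 °C so the alkenylcopper is protonated with retention, placing the oxygenated chain cis to the ester (2Z), the geometry that later becomes the cis-epoxide.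

Step 4
Reactants: 4 methyl (2Z)-5-[(4-methoxybenzyl)oxy]-3-methylpent-2-enoate
Product: 5 (2Z)-5-[(4-methoxybenzyl)oxy]-3-methylpent-2-en-1-ol
Conditions: iBu2AlH, CH2Cl2, −78 °C; Rochelle salt
Reagents that add atoms: none
Why: 1,2-Reduction of the enoate by the aluminium hydride; the alkene geometry is not touched.

Step 5
Reactants: 5 (2Z)-5-[(4-methoxybenzyl)oxy]-3-methylpent-2-en-1-ol
Product: 6 (2Z)-5-[(4-methoxybenzyl)oxy]-3-methylpent-2-enal
Conditions: MnO2, CH2Cl2, rt
Reagents that add atoms: none
Why: Allylic oxidation with MnO2; the neutral heterogeneous oxidant should keep Z to E isomerisation of the enal low, and the aldehyde is used at once.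

Step 6
Reactants: 6 (2Z)-5-[(4-methoxybenzyl)oxy]-3-methylpent-2-enal; 7 methyl propiolate
Product: 8 methyl (4S,5Z)-4-hydroxy-8-[(4-methoxybenzyl)oxy]-6-methyloct-5-en-2-ynoate
Conditions: (R,R)-ProPhenol (20 mol %), Me2Zn, Ph3PO, toluene, 0–4 °C
Reagents that add atoms: none
Why: Zinc–ProPhenol catalysed asymmetric alkynylation of an enal; the dinuclear zinc catalyst binds aldehyde and zinc alkynylide and delivers the alkynyl group to one face, which sets C6 (4S in 8) by reagent control.

Step 7
Reactants: 8 methyl (4S,5Z)-4-hydroxy-8-[(4-methoxybenzyl)oxy]-6-methyloct-5-en-2-ynoate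
Product: 10 (5S)-3-(hydroxymethyl)-4-iodo-5-[(1Z)-4-[(4-methoxybenzyl)oxy]-2-methylbut-1-en-1-yl]furan-2(5H)-one, via iodo hydroxy ester 9 (not isolated)
Conditions: MgI2, CH2O (from paraformaldehyde), CH2Cl2, 0 °C → rt
Reagents that add atoms: magnesium diiodide (MgI2), [Mg+2].[I-].[I-]; formaldehyde, C=O
Why: Iodide-triggered halo-aldol of an ynoate (iodo Baylis–Hillman type) followed by lactonisation; iodide adds to C7, the magnesium allenolate is hydroxymethylated at C11, and the isomer with C6–O cis to the ester closes irreversibly while the other should equilibrate by iodide addition–elimination. It is run before any epoxide exists because MgI2 opens epoxides; C6 is not involved.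

Step 8
Reactants: 10 (5S)-3-(hydroxymethyl)-4-iodo-5-[(1Z)-4-[(4-methoxybenzyl)oxy]-2-methylbut-1-en-1-yl]furan-2(5H)-one
Product: 11 (5S)-4-iodo-5-[(1Z)-4-[(4-methoxybenzyl)oxy]-2-methylbut-1-en-1-yl]-3-[(triethylsilyloxy)methyl]furan-2(5H)-one
Conditions: Et3SiCl, imidazole, CH2Cl2, 0 °C
Reagents that add atoms: chlorotriethylsilane, CC[Si](Cl)(CC)CC
Why: Silyl ether formation; C13 stays a silyl ether until after ring closure because an allylic acetate there would ionise with zerovalent nickel or palladium.

Step 9
Reactants: 12 (S)-lactic acid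
Product: 13 (2S,5S)-2-tert-butyl-5-methyl-1,3-dioxolan-4-one
Conditions: pivalaldehyde, TsOH (cat.), H2SO4 (cat.), pentane, reflux (water separator); crystallisation
Reagents that add atoms: pivalaldehyde, CC(C)(C)C=O
Why: Acid-catalysed acetalisation (self-regeneration of stereocentres); the cis acetal is favoured thermodynamically and is purified by crystallisation, so the lactate configuration is stored in the acetal carbon.

Step 10
Reactants: 13 (2S,5S)-2-tert-butyl-5-methyl-1,3-dioxolan-4-one
Product: 14 (2S,5R)-2-tert-butyl-5-methyl-5-(3-methylbut-2-en-1-yl)-1,3-dioxolan-4-one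
Conditions: LiN(iPr)2, THF, −78 °C; prenyl bromide, −78 → −30 °C
Reagents that add atoms: 1-bromo-3-methylbut-2-ene, CC(C)=CCBr
Why: Enolate alkylation; the planar lithium enolate is attacked anti to the tert-butyl group, so the prenyl group takes the place of hydrogen with overall retention and creates quaternary C10 (5R).

Step 11
Reactants: 14 (2S,5R)-2-tert-butyl-5-methyl-5-(3-methylbut-2-en-1-yl)-1,3-dioxolan-4-one
Product: 15 prop-2-en-1-yl (2R)-2-hydroxy-2,5-dimethylhex-4-enoate
Conditions: allyl alcohol, NaH (10 mol %), 0 °C → rt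
Reagents that add atoms: prop-2-en-1-ol, C=CCO
Why: Alkoxide-catalysed transesterification; allyloxide opens the acetal lactone and the hemiacetal alkoxide loses pivalaldehyde; the quaternary centre cannot epimerise.

Step 12
Reactants: 15 prop-2-en-1-yl (2R)-2-hydroxy-2,5-dimethylhex-4-enoate
Product: 16 prop-2-en-1-yl (2R)-2-acetoxy-2,5-dimethylhex-4-enoate
Conditions: Ac2O, DMAP, Et3N, CH2Cl2, rt → 40 °C
Reagents that add atoms: acetic anhydride, CC(=O)OC(C)=O
Why: DMAP-catalysed acylation of a tertiary alcohol; the C10 acetate is installed while no sensitive group is present.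

Step 13
Reactants: 16 prop-2-en-1-yl (2R)-2-acetoxy-2,5-dimethylhex-4-enoate
Product: 18 prop-2-en-1-yl (2R)-2-acetoxy-2-methyl-4-oxobutanoate, via ozonide 17 (not isolated)
Conditions: O3, CH2Cl2, −78 °C, Sudan Red 7B end point; Me2S, −78 °C → rt
Reagents that add atoms: ozone, [O-][O+]=O
Why: Chemoselective ozonolysis; the electron-rich trisubstituted alkene should react far faster than the allyl ester alkene, and reductive work-up gives the C8 aldehyde, which is used at once because a β-acetoxy aldehyde eliminates with base.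

Step 14
Reactants: 11 (5S)-4-iodo-5-[(1Z)-4-[(4-methoxybenzyl)oxy]-2-methylbut-1-en-1-yl]-3-[(triethylsilyloxy)methyl]furan-2(5H)-one; 18 prop-2-en-1-yl (2R)-2-acetoxy-2-methyl-4-oxobutanoate
Product: 19 prop-2-en-1-yl (2R)-2-acetoxy-4-hydroxy-4-{(2S)-2-[(1Z)-4-[(4-methoxybenzyl)oxy]-2-methylbut-1-en-1-yl]-5-oxo-4-[(triethylsilyloxy)methyl]-2,5-dihydrofuran-3-yl}-2-methylbutanoate (both C8 epimers)
Conditions: CrCl2 (5 equiv), NiCl2 (2 mol %), DMSO, rt
Reagents that add atoms: none
Why: Nozaki–Hiyama–Kishi coupling; zerovalent nickel inserts into the activated C7–I bond, the alkenyl group passes to trivalent chromium and adds to the aldehyde, forming C7–C8 under neutral conditions. No useful facial bias is expected at C8, so both epimers are taken on to the ketone.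

Step 15
Reactants: 19 C8 carbinol (both epimers)
Product: 20 prop-2-en-1-yl (2R)-2-acetoxy-4-{(2S)-2-[(1Z)-4-[(4-methoxybenzyl)oxy]-2-methylbut-1-en-1-yl]-5-oxo-4-[(triethylsilyloxy)methyl]-2,5-dihydrofuran-3-yl}-2-methyl-4-oxobutanoate
Conditions: Dess–Martin periodinane, NaHCO3, CH2Cl2, 0 °C → rt
Reagents that add atoms: none
Why: Dess–Martin oxidation; it converges the two C8 epimers into one ketone and is buffered so that the β-acetoxy ketone does not eliminate.

Step 16
Reactants: 20 C8 ketone
Product: 21 prop-2-en-1-yl (2R,4S)-2-acetoxy-4-hydroxy-4-{(2S)-2-[(1Z)-4-[(4-methoxybenzyl)oxy]-2-methylbut-1-en-1-yl]-5-oxo-4-[(triethylsilyloxy)methyl]-2,5-dihydrofuran-3-yl}-2-methylbutanoate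
Conditions: (R)-2-methyl-CBS-oxazaborolidine, catecholborane, toluene, −78 °C
Reagents that add atoms: none
Why: Corey–Bakshi–Shibata reduction; the fully substituted alkenyl carbon C7 acts as the large group and the C9 methylene as the small one, so the (R)-catalyst should deliver hydride to give 8S. Catecholborane leaves the esters and the allyl alkene alone.

Step 17
Reactants: 21 (8S)-carbinol
Product: 22 prop-2-en-1-yl (2R,4S)-2-acetoxy-4-{(2S)-2-[(1Z)-4-[(4-methoxybenzyl)oxy]-2-methylbut-1-en-1-yl]-5-oxo-4-[(triethylsilyloxy)methyl]-2,5-dihydrofuran-3-yl}-2-methyl-4-(triethylsilyloxy)butanoate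
Conditions: Et3SiOTf, 2,6-lutidine, CH2Cl2, −78 °C
Reagents that add atoms: triethylsilyl trifluoromethanesulfonate, CC[Si](CC)(CC)OS(=O)(=O)C(F)(F)F
Why: Silylation with a silyl triflate; at −78 °C it should outrun lactonisation of the C8 hydroxyl onto the allyl ester and 1,3-migration of the C10 acetate.

Step 18
Reactants: 22 bis(triethylsilyl) ether with 4Z alkene
Product: 23 prop-2-en-1-yl (2R,4S)-2-acetoxy-4-{(2R)-2-[(2S,3R)-3-{2-[(4-methoxybenzyl)oxy]ethyl}-3-methyloxiran-2-yl]-5-oxo-4-[(triethylsilyloxy)methyl]-2,5-dihydrofuran-3-yl}-2-methyl-4-(triethylsilyloxy)butanoate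
Conditions: mCPBA, NaHCO3, CH2Cl2, 0 °C
Reagents that add atoms: 3-chloroperbenzoic acid, OOC(=O)c1cccc(Cl)c1
Why: Prilezhaev epoxidation of the only electron-rich alkene. A(1,3) strain with the cis C3 methylene holds C6–H in the alkene plane, the C7 substituent with its silyloxy chain covers one face, and the peracid should add syn to the lactone oxygen, giving 4R,5S.

Step 19
Reactants: 23 epoxide with PMB ether
Product: 24 prop-2-en-1-yl (2R,4S)-2-acetoxy-4-{(2R)-2-[(2S,3R)-3-(2-hydroxyethyl)-3-methyloxiran-2-yl]-5-oxo-4-[(triethylsilyloxy)methyl]-2,5-dihydrofuran-3-yl}-2-methyl-4-(triethylsilyloxy)butanoate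
Conditions: DDQ, CH2Cl2/pH 7 buffer, 0 °C → rt
Reagents that add atoms: none
Why: Oxidative cleavage of the PMB ether; the buffered two-phase medium keeps the epoxide and the silyl ethers intact.

Step 20
Reactants: 24 C2 alcohol
Product: 25 prop-2-en-1-yl (2R,4S)-2-acetoxy-4-{(2R)-2-[(2S,3R)-3-(2-iodoethyl)-3-methyloxiran-2-yl]-5-oxo-4-[(triethylsilyloxy)methyl]-2,5-dihydrofuran-3-yl}-2-methyl-4-(triethylsilyloxy)butanoate
Conditions: I2, PPh3, imidazole, CH2Cl2, 0 °C
Reagents that add atoms: iodine, II
Why: Appel-type iodination of the primary alcohol; fast and near neutral, and done before the thioester exists so that the active ester never meets imidazole.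

Step 21
Reactants: 25 allyl ester iodide
Product: 26 (2R,4S)-2-acetoxy-4-{(2R)-2-[(2S,3R)-3-(2-iodoethyl)-3-methyloxiran-2-yl]-5-oxo-4-[(triethylsilyloxy)methyl]-2,5-dihydrofuran-3-yl}-2-methyl-4-(triethylsilyloxy)butanoic acid
Conditions: Pd(PPh3)4 (5 mol %), N-methylaniline, THF, 0 °C → rt
Reagents that add atoms: none
Why: Palladium-catalysed allyl transfer (Tsuji–Trost deallylation) to a weakly basic amine; zerovalent palladium with PPh3 adds to the allyl ester far faster than to an unactivated primary iodide, and no allylic acetate is present to compete.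

Step 22
Reactants: 26 C1 acid
Product: 27 S-pyridin-2-yl (2R,4S)-2-acetoxy-4-{(2R)-2-[(2S,3R)-3-(2-iodoethyl)-3-methyloxiran-2-yl]-5-oxo-4-[(triethylsilyloxy)methyl]-2,5-dihydrofuran-3-yl}-2-methyl-4-(triethylsilyloxy)butanethioate
Conditions: 2,2'-dipyridyl disulfide, PPh3, CH2Cl2, rt
Reagents that add atoms: 2,2'-dipyridyl disulfide, c1ccc(SSc2ccccn2)nc1
Why: Redox condensation of the acid with disulfide and phosphine (Mukaiyama-type thioesterification); neutral, and the product is purified quickly to remove the thiol by-product, which could alkylate at C2.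

Step 23
Reactants: 27 seco 2-pyridyl thioester iodide
Product: 28 (4R,5S,6R,8S,10R)-10-acetoxy-4,5-epoxy-1-oxo-8,13-bis(triethylsilyloxy)germacr-7(11)-en-12,6-olide
Conditions: NiBr2(dtbbpy) (30 mol %), Zn dust, DMA, 25 °C, syringe-pump addition of 27, final 1 mM
Reagents that add atoms: none
Why: Proposed new method: zinc reduces NiBr2(dtbbpy) to zerovalent nickel, which inserts into the chelating 2-pyridyl acyl–sulfur bond at C1; univalent nickel abstracts iodine from C2, the primary radical is captured by the acylnickel of the same molecule, and reductive elimination from trivalent nickel forms the C1–C2 ketone bond. The closest known reaction is the intermolecular nickel-catalysed reductive ketone synthesis from 2-pyridyl thioesters or acid chlorides and alkyl iodides; closing a ring of this size with it is the untested part. The ten-membered carbocycle is closed by acyl–alkyl bond formation between C1 and C2 through an eleven-membered acyl(alkyl)nickel species. No stereocentre is formed and none is at risk, because no enolate, alkoxide or acid is present and C10 is quaternary. Chemoselectivity rests on the substrate: the only allylic oxygen with a free rotor, at C13, is a silyl ether and not an acetate; the lactone C6–O bond lies in the plane of the C7=C11 alkene and cannot ionise to an allyl complex; and the epoxide is two carbons from the radical centre. Ring closure over oligomerisation is favoured by slow addition to about 1 mM and by the cis-epoxide and the butenolide, which hold four of the ten ring atoms in a bent array.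

Step 24
Reactants: 28 macrocyclic bis(triethylsilyl) ether
Product: 29 (4R,5S,6R,8S,10R)-10-acetoxy-4,5-epoxy-8,13-dihydroxy-1-oxogermacr-7(11)-en-12,6-olide
Conditions: HF·pyridine, pyridine, THF, 0 °C → rt
Reagents that add atoms: none
Why: Fluoride-mediated desilylation buffered with pyridine; it removes both silyl ethers without base strong enough to deprotonate C6 and without free acid at the epoxide.

Step 25
Reactants: 29 8,13-diol
Product: 30 (4R,5S,6R,8S,10R)-10,13-diacetoxy-4,5-epoxy-8-hydroxy-1-oxogermacr-7(11)-en-12,6-olide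
Conditions: Ac2O (1.1 equiv), 2,4,6-collidine, CH2Cl2, −40 → 0 °C
Reagents that add atoms: acetic anhydride, CC(=O)OC(C)=O
Why: Selective acylation of the primary alcohol; the unhindered C13 hydroxyl should be acetylated well before the hindered secondary C8 hydroxyl with a weak, bulky base.

Step 26
Reactants: 30 8-hydroxy 13-acetate
Product: 31 CNP0172381.2, (4R,5S,6R,8S,10R)-10,13-diacetoxy-4,5-epoxy-8-(methacryloyloxy)-1-oxogermacr-7(11)-en-12,6-olide
Conditions: methacrylic anhydride, DMAP (cat.), pyridine, CH2Cl2, 0 °C → rt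
Reagents that add atoms: methacrylic anhydride, C=C(C)C(=O)OC(=O)C(C)=C
Why: DMAP-catalysed esterification; the acylation of the C8 hydroxyl with retention at 0 °C should be faster than acetyl migration from C10 or deprotonation at C6.

## Compound list

1 | but-3-yn-1-ol | OCCC#C | starting material
2 | 1-[(but-3-yn-1-yloxy)methyl]-4-methoxybenzene | C#CCCOCc1ccc(OC)cc1 | intermediate
3 | methyl 5-[(4-methoxybenzyl)oxy]pent-2-ynoate | COC(=O)C#CCCOCc1ccc(OC)cc1 | intermediate
4 | methyl (2Z)-5-[(4-methoxybenzyl)oxy]-3-methylpent-2-enoate | COC(=O)/C=C(/C)CCOCc1ccc(OC)cc1 | intermediate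
5 | (2Z)-5-[(4-methoxybenzyl)oxy]-3-methylpent-2-en-1-ol | OC/C=C(/C)CCOCc1ccc(OC)cc1 | intermediate
6 | (2Z)-5-[(4-methoxybenzyl)oxy]-3-methylpent-2-enal | O=C/C=C(/C)CCOCc1ccc(OC)cc1 | intermediate
7 | methyl propiolate | C#CC(=O)OC | starting material
8 | methyl (4S,5Z)-4-hydroxy-8-[(4-methoxybenzyl)oxy]-6-methyloct-5-en-2-ynoate | COC(=O)C#C[C@@H](O)/C=C(/C)CCOCc1ccc(OC)cc1 | intermediate
9 | methyl (2E,4S,5Z)-4-hydroxy-2-(hydroxymethyl)-3-iodo-8-[(4-methoxybenzyl)oxy]-6-methylocta-2,5-dienoate | COC(=O)/C(CO)=C(I)\[C@@H](O)/C=C(/C)CCOCc1ccc(OC)cc1 | intermediate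
10 | (5S)-3-(hydroxymethyl)-4-iodo-5-[(1Z)-4-[(4-methoxybenzyl)oxy]-2-methylbut-1-en-1-yl]furan-2(5H)-one | OCC1=C(I)[C@H](/C=C(/C)CCOCc2ccc(OC)cc2)OC1=O | intermediate
11 | (5S)-4-iodo-5-[(1Z)-4-[(4-methoxybenzyl)oxy]-2-methylbut-1-en-1-yl]-3-[(triethylsilyloxy)methyl]furan-2(5H)-one | CC[Si](CC)(CC)OCC1=C(I)[C@H](/C=C(/C)CCOCc2ccc(OC)cc2)OC1=O | intermediate
12 | (S)-lactic acid | C[C@H](O)C(=O)O | starting material
13 | (2S,5S)-2-tert-butyl-5-methyl-1,3-dioxolan-4-one | C[C@@H]1O[C@H](C(C)(C)C)OC1=O | intermediate
14 | (2S,5R)-2-tert-butyl-5-methyl-5-(3-methylbut-2-en-1-yl)-1,3-dioxolan-4-one | C[C@]1(CC=C(C)C)O[C@H](C(C)(C)C)OC1=O | intermediate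
15 | prop-2-en-1-yl (2R)-2-hydroxy-2,5-dimethylhex-4-enoate | C=CCOC(=O)[C@](C)(O)CC=C(C)C | intermediate
16 | prop-2-en-1-yl (2R)-2-acetoxy-2,5-dimethylhex-4-enoate | C=CCOC(=O)[C@](C)(OC(C)=O)CC=C(C)C | intermediate
17 | prop-2-en-1-yl (2R)-2-acetoxy-3-(5,5-dimethyl-1,2,4-trioxolan-3-yl)-2-methylpropanoate | C=CCOC(=O)[C@](C)(OC(C)=O)CC1OOC(C)(C)O1 | intermediate
18 | prop-2-en-1-yl (2R)-2-acetoxy-2-methyl-4-oxobutanoate | C=CCOC(=O)[C@](C)(OC(C)=O)CC=O | intermediate
19 | prop-2-en-1-yl (2R)-2-acetoxy-4-hydroxy-4-{(2S)-2-[(1Z)-4-[(4-methoxybenzyl)oxy]-2-methylbut-1-en-1-yl]-5-oxo-4-[(triethylsilyloxy)methyl]-2,5-dihydrofuran-3-yl}-2-methylbutanoate, both C4 epimers | OC(C[C@@](C)(OC(C)=O)C(=O)OCC=C)C1=C(CO[Si](CC)(CC)CC)C(=O)O[C@H]1/C=C(/C)CCOCc1ccc(OC)cc1 | intermediate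
20 | prop-2-en-1-yl (2R)-2-acetoxy-4-{(2S)-2-[(1Z)-4-[(4-methoxybenzyl)oxy]-2-methylbut-1-en-1-yl]-5-oxo-4-[(triethylsilyloxy)methyl]-2,5-dihydrofuran-3-yl}-2-methyl-4-oxobutanoate | O=C(C[C@@](C)(OC(C)=O)C(=O)OCC=C)C1=C(CO[Si](CC)(CC)CC)C(=O)O[C@H]1/C=C(/C)CCOCc1ccc(OC)cc1 | intermediate
21 | prop-2-en-1-yl (2R,4S)-2-acetoxy-4-hydroxy-4-{(2S)-2-[(1Z)-4-[(4-methoxybenzyl)oxy]-2-methylbut-1-en-1-yl]-5-oxo-4-[(triethylsilyloxy)methyl]-2,5-dihydrofuran-3-yl}-2-methylbutanoate | O[C@@H](C[C@@](C)(OC(C)=O)C(=O)OCC=C)C1=C(CO[Si](CC)(CC)CC)C(=O)O[C@H]1/C=C(/C)CCOCc1ccc(OC)cc1 | intermediate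
22 | prop-2-en-1-yl (2R,4S)-2-acetoxy-4-{(2S)-2-[(1Z)-4-[(4-methoxybenzyl)oxy]-2-methylbut-1-en-1-yl]-5-oxo-4-[(triethylsilyloxy)methyl]-2,5-dihydrofuran-3-yl}-2-methyl-4-(triethylsilyloxy)butanoate | CC[Si](CC)(CC)O[C@@H](C[C@@](C)(OC(C)=O)C(=O)OCC=C)C1=C(CO[Si](CC)(CC)CC)C(=O)O[C@H]1/C=C(/C)CCOCc1ccc(OC)cc1 | intermediate
23 | prop-2-en-1-yl (2R,4S)-2-acetoxy-4-{(2R)-2-[(2S,3R)-3-{2-[(4-methoxybenzyl)oxy]ethyl}-3-methyloxiran-2-yl]-5-oxo-4-[(triethylsilyloxy)methyl]-2,5-dihydrofuran-3-yl}-2-methyl-4-(triethylsilyloxy)butanoate | CC[Si](CC)(CC)O[C@@H](C[C@@](C)(OC(C)=O)C(=O)OCC=C)C1=C(CO[Si](CC)(CC)CC)C(=O)O[C@H]1[C@@H]1O[C@]1(C)CCOCc1ccc(OC)cc1 | intermediate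
24 | prop-2-en-1-yl (2R,4S)-2-acetoxy-4-{(2R)-2-[(2S,3R)-3-(2-hydroxyethyl)-3-methyloxiran-2-yl]-5-oxo-4-[(triethylsilyloxy)methyl]-2,5-dihydrofuran-3-yl}-2-methyl-4-(triethylsilyloxy)butanoate | CC[Si](CC)(CC)O[C@@H](C[C@@](C)(OC(C)=O)C(=O)OCC=C)C1=C(CO[Si](CC)(CC)CC)C(=O)O[C@H]1[C@@H]1O[C@]1(C)CCO | intermediate
25 | prop-2-en-1-yl (2R,4S)-2-acetoxy-4-{(2R)-2-[(2S,3R)-3-(2-iodoethyl)-3-methyloxiran-2-yl]-5-oxo-4-[(triethylsilyloxy)methyl]-2,5-dihydrofuran-3-yl}-2-methyl-4-(triethylsilyloxy)butanoate | CC[Si](CC)(CC)O[C@@H](C[C@@](C)(OC(C)=O)C(=O)OCC=C)C1=C(CO[Si](CC)(CC)CC)C(=O)O[C@H]1[C@@H]1O[C@]1(C)CCI | intermediate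
26 | (2R,4S)-2-acetoxy-4-{(2R)-2-[(2S,3R)-3-(2-iodoethyl)-3-methyloxiran-2-yl]-5-oxo-4-[(triethylsilyloxy)methyl]-2,5-dihydrofuran-3-yl}-2-methyl-4-(triethylsilyloxy)butanoic acid | CC[Si](CC)(CC)O[C@@H](C[C@@](C)(OC(C)=O)C(=O)O)C1=C(CO[Si](CC)(CC)CC)C(=O)O[C@H]1[C@@H]1O[C@]1(C)CCI | intermediate
27 | S-pyridin-2-yl (2R,4S)-2-acetoxy-4-{(2R)-2-[(2S,3R)-3-(2-iodoethyl)-3-methyloxiran-2-yl]-5-oxo-4-[(triethylsilyloxy)methyl]-2,5-dihydrofuran-3-yl}-2-methyl-4-(triethylsilyloxy)butanethioate | CC[Si](CC)(CC)O[C@@H](C[C@@](C)(OC(C)=O)C(=O)Sc1ccccn1)C1=C(CO[Si](CC)(CC)CC)C(=O)O[C@H]1[C@@H]1O[C@]1(C)CCI | intermediate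
28 | (4R,5S,6R,8S,10R)-10-acetoxy-4,5-epoxy-1-oxo-8,13-bis(triethylsilyloxy)germacr-7(11)-en-12,6-olide | CC[Si](CC)(CC)O[C@H]1C[C@@](C)(OC(C)=O)C(=O)CC[C@@]2(C)O[C@H]2[C@@H]2OC(=O)C(CO[Si](CC)(CC)CC)=C12 | intermediate
29 | (4R,5S,6R,8S,10R)-10-acetoxy-4,5-epoxy-8,13-dihydroxy-1-oxogermacr-7(11)-en-12,6-olide | O[C@H]1C[C@@](C)(OC(C)=O)C(=O)CC[C@@]2(C)O[C@H]2[C@@H]2OC(=O)C(CO)=C12 | intermediate
30 | (4R,5S,6R,8S,10R)-10,13-diacetoxy-4,5-epoxy-8-hydroxy-1-oxogermacr-7(11)-en-12,6-olide | O[C@H]1C[C@@](C)(OC(C)=O)C(=O)CC[C@@]2(C)O[C@H]2[C@@H]2OC(=O)C(COC(C)=O)=C12 | intermediate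
31 | CNP0172381.2, (4R,5S,6R,8S,10R)-10,13-diacetoxy-4,5-epoxy-8-(methacryloyloxy)-1-oxogermacr-7(11)-en-12,6-olide | C=C(C)C(=O)O[C@H]1C[C@@](C)(OC(C)=O)C(=O)CC[C@@]2(C)O[C@H]2[C@@H]2OC(=O)C(COC(C)=O)=C12 | target

## Step count and least certain steps

Total: 26 steps. Longest linear sequence: 21 steps (steps 1–8 and 14–26, from but-3-yn-1-ol); the lactate branch is steps 9–13.

Step 23 (key step, proposed new method). The most likely failures are:
- intermolecular acyl–alkyl coupling outrunning ring closure, because a ten-membered ring is entropically and transannularly disfavoured;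
- hydrogen-atom transfer from the doubly activated C6–H to the C2 radical through a six-membered transition state, or 6-exo addition of that radical to C7, before the radical is captured at nickel;
- protodehalogenation through an alkylzinc;
- loss of CO from the hindered α-acetoxy acylnickel.

Fallback with known chemistry, setting out from acid 26: BH3·SMe2 reduction of the acid gives the C1 primary alcohol F1, which is oxidised at once by Dess–Martin oxidation to the non-enolisable C1 aldehyde F2. A cobalt-catalysed chromium Barbier cyclisation of the primary iodide onto the aldehyde (CrCl2, catalytic CoPc (cobalt phthalocyanine, C32H16CoN8), DMF, high dilution) would give the macrocyclic C1 carbinol F3 as a mixture of epimers. Dess–Martin oxidation of that mixture returns to the route at ketone 28.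

Step 7. The iodide addition–aldol may stop at the geometric isomer that has iodine cis to the ester and cannot lactonise, if equilibration by iodide addition–elimination is slow. The magnesium salt may also ionise the allylic, propargylic C6–O bond and erode the C6 configuration.

Fallback that swaps the roles of the two carbinol carbons, setting out from aldehyde 18 and methyl propiolate 7: ProPhenol/Me2Zn alkynylation of 18 gives the C8 propargylic alcohol F4 (C8 set by the catalyst), which is silylated to the triethylsilyl ether F5. MgI2 and formaldehyde then give the (Z)-iodo hydroxymethyl enoate F6; here the usual isomer with iodine cis to the ester is the one needed. Silylation gives the bis(triethylsilyl) ether F7. CrCl2/NiCl2 coupling of F7 with enal 6 and spontaneous lactonisation of the C6 alkoxide onto the methyl ester rejoins the route at 22. The price is that C6 is then formed without reagent control and its epimers must be separated.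

Step 14. The alkenylchromium derived from 11 has the lactone C6–O bond anti-periplanar to the C7–metal bond, so β-elimination with ring opening to an allenoate may compete with addition. Insertion of zerovalent nickel into the allyl ester of 18 is a second possible drain.

Fallback without an alkenylchromium, setting out from 11 and 18: Pd(PPh3)4 with Me3Sn–SnMe3 converts 11 into the 4-(trimethylstannyl)butenolide F8. Pinnick oxidation of 18 (NaClO2, NaH2PO4, 2-methylbut-2-ene) gives the carboxylic acid F9, and oxalyl chloride with catalytic DMF gives the acid chloride F10. Stille acylation of F8 with F10 (PdCl2(PPh3)2, toluene, 60 °C) gives ketone 20 directly, so the fallback also bypasses step 15.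

Step 18. Poor facial selectivity is the risk: the electrostatic preference of a peracid to attack anti to an allylic C–O bond works against the steric preference for the face syn to the lactone oxygen, and no hydroxyl directs the reagent.

Fallback with catalyst control, setting out from 22: DDQ removes the PMB ether first to give the homoallylic alcohol F11. A vanadium-catalysed epoxidation directed by the C2 hydroxyl (VO(OiPr)3, a chiral C2-symmetric bishydroxamic acid ligand, cumene hydroperoxide, toluene, 0 °C) then selects the alkene face through the ligand, and the product is epoxy alcohol 24, where the route is rejoined.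

## Further compounds

F1 | step 23 | (5R)-4-[(1S,3R)-3-acetoxy-4-hydroxy-3-methyl-1-(triethylsilyloxy)butyl]-5-[(2S,3R)-3-(2-iodoethyl)-3-methyloxiran-2-yl]-3-[(triethylsilyloxy)methyl]furan-2(5H)-one | CC[Si](CC)(CC)O[C@@H](C[C@@](C)(OC(C)=O)CO)C1=C(CO[Si](CC)(CC)CC)C(=O)O[C@H]1[C@@H]1O[C@]1(C)CCI
F2 | step 23 | (2R,4S)-2-acetoxy-4-{(2R)-2-[(2S,3R)-3-(2-iodoethyl)-3-methyloxiran-2-yl]-5-oxo-4-[(triethylsilyloxy)methyl]-2,5-dihydrofuran-3-yl}-2-methyl-4-(triethylsilyloxy)butanal | CC[Si](CC)(CC)O[C@@H](C[C@@](C)(OC(C)=O)C=O)C1=C(CO[Si](CC)(CC)CC)C(=O)O[C@H]1[C@@H]1O[C@]1(C)CCI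
F3 | step 23 | (4R,5S,6R,8S,10R)-10-acetoxy-4,5-epoxy-1-hydroxy-8,13-bis(triethylsilyloxy)germacr-7(11)-en-12,6-olide, both C1 epimers | CC[Si](CC)(CC)O[C@H]1C[C@@](C)(OC(C)=O)C(O)CC[C@@]2(C)O[C@H]2[C@@H]2OC(=O)C(CO[Si](CC)(CC)CC)=C12
F4 | step 7 | 1-methyl 7-(prop-2-en-1-yl) (4S,6R)-6-acetoxy-4-hydroxy-6-methylhept-2-ynedioate | COC(=O)C#C[C@@H](O)C[C@@](C)(OC(C)=O)C(=O)OCC=C
F5 | step 7 | 1-methyl 7-(prop-2-en-1-yl) (4S,6R)-6-acetoxy-6-methyl-4-(triethylsilyloxy)hept-2-ynedioate | COC(=O)C#C[C@@H](O[Si](CC)(CC)CC)C[C@@](C)(OC(C)=O)C(=O)OCC=C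
F6 | step 7 | 1-methyl 7-(prop-2-en-1-yl) (2Z,4S,6R)-6-acetoxy-2-(hydroxymethyl)-3-iodo-6-methyl-4-(triethylsilyloxy)hept-2-enedioate | COC(=O)/C(CO)=C(\I)[C@@H](O[Si](CC)(CC)CC)C[C@@](C)(OC(C)=O)C(=O)OCC=C
F7 | step 7 | 1-methyl 7-(prop-2-en-1-yl) (2Z,4S,6R)-6-acetoxy-3-iodo-6-methyl-4-(triethylsilyloxy)-2-[(triethylsilyloxy)methyl]hept-2-enedioate | COC(=O)/C(CO[Si](CC)(CC)CC)=C(\I)[C@@H](O[Si](CC)(CC)CC)C[C@@](C)(OC(C)=O)C(=O)OCC=C
F8 | step 14 | (5S)-5-[(1Z)-4-[(4-methoxybenzyl)oxy]-2-methylbut-1-en-1-yl]-3-[(triethylsilyloxy)methyl]-4-(trimethylstannyl)furan-2(5H)-one | C[Sn](C)(C)C1=C(CO[Si](CC)(CC)CC)C(=O)O[C@H]1/C=C(/C)CCOCc1ccc(OC)cc1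
F9 | step 14 | (3R)-3-acetoxy-3-methyl-4-oxo-4-(prop-2-en-1-yloxy)butanoic acid | OC(=O)C[C@@](C)(OC(C)=O)C(=O)OCC=C
F10 | step 14 | prop-2-en-1-yl (2R)-2-acetoxy-4-chloro-2-methyl-4-oxobutanoate | ClC(=O)C[C@@](C)(OC(C)=O)C(=O)OCC=C
F11 | step 18 | prop-2-en-1-yl (2R,4S)-2-acetoxy-4-{(2S)-2-[(1Z)-4-hydroxy-2-methylbut-1-en-1-yl]-5-oxo-4-[(triethylsilyloxy)methyl]-2,5-dihydrofuran-3-yl}-2-methyl-4-(triethylsilyloxy)butanoate | CC[Si](CC)(CC)O[C@@H](C[C@@](C)(OC(C)=O)C(=O)OCC=C)C1=C(CO[Si](CC)(CC)CC)C(=O)O[C@H]1/C=C(/C)CCO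
A1 | alternative 1 | saturated 12,6-lactone with C11 allyl ester and C8 chloroacetate on the 10-acetoxy-4,5-epoxy-1-oxogermacrane ring (C7 and C11 drawn as one diastereomer) | ClCC(=O)O[C@H]1C[C@@](C)(OC(C)=O)C(=O)CC[C@@]2(C)O[C@H]2[C@@H]2OC(=O)[C@@H](C(=O)OCC=C)[C@H]12
A2 | alternative 1 | C6 allyl diazomalonate of (4R,5S,6R,8R,10R)-10-acetoxy-8-(chloroacetoxy)-4,5-epoxy-6-hydroxycyclodecan-1-one skeleton | ClCC(=O)O[C@H]1C[C@@](C)(OC(C)=O)C(=O)CC[C@@]2(C)O[C@H]2[C@H](OC(=O)C(=[N+]=[N-])C(=O)OCC=C)C1
A3 | alternative 2 | (8S)-8-[(4-methoxybenzyl)oxy]germacra-4Z,1(10)E-dien-6-one (ten-membered dienone without C11–C13) | COc1ccc(CO[C@H]2C/C(C)=C/CC/C(C)=C\C(=O)C2)cc1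
A4 | alternative 2 | (1S,6S)-1-{(E)-2-[(4-methoxybenzyl)oxy]ethenyl}-3-methyl-6-(prop-1-en-2-yl)cyclohex-2-en-1-ol | COc1ccc(CO/C=C/[C@]2(O)C=C(C)CC[C@H]2C(C)=C)cc1
A5 | alternative 3 | (6S,8S,10R)-10,13-diacetoxy-1-oxo-8-(triethylsilyloxy)germacra-4Z,7(11)-dien-12,6-olide | CC[Si](CC)(CC)O[C@H]1C[C@@](C)(OC(C)=O)C(=O)CC/C(C)=C\[C@@H]2OC(=O)C(COC(C)=O)=C12
A6 | alternative 3 | methyl (2Z,4S,6R,10Z)-6-acetoxy-2-(acetoxymethyl)-3-iodo-6,10-dimethyl-7,12-dioxo-4-(triethylsilyloxy)dodeca-2,10-dienoate | CC[Si](CC)(CC)O[C@@H](C[C@@](C)(OC(C)=O)C(=O)CC/C(C)=C\C=O)/C(I)=C(\COC(C)=O)C(=O)OC
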